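**Plan**
- Locants are those of the hexahydronaphthalene core of the target: ring A = C-1, C-2, C-3, C-4, C-4a, C-8a; ring B = C-4a, C-5, C-6, C-7, C-8, C-8a.
- Retrosynthesis: first the ester carbon on C-1 is removed, back to an allylsilane at C-3 with the alkene at C-1=C-2. Then C-3–C-4 and C-4a–C-8a are cut together (intramolecular Diels–Alder reaction). Then the C-1=C-8a alkene of the open chain (cross-metathesis) and the bonds around the tetrasubstituted C-6=C-7 alkene (carbocupration/iodination, Stille coupling) are cut.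
- Enabling feature: the C-4–C-4a bond carries the C-4 ester at one end and the ring B ketone C-5 at the other, so it is a cis-4-oxobutenoate dienophile. It is masked as a menthyl pseudo-ester (5-alkoxybutenolide, C-5 as ketal carbon). C-3, C-2, C-1 and C-8a form a 1-silyl diene tied to it through C-5 to C-8.
- Forward: open-chain triene, then rings A and B closed together in one cycloaddition, then anti SE2′ carbamoylation at C-1 (moves the alkene to C-2=C-3), then amide to ester, then release of the C-5 ketone and C-4 ester.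
- Stereochemistry: absolute control from the resolved ketal carbon (removed at the end); C-4, C-4a and C-8a from the cycloaddition (ring-locked Z dienophile, E,E diene, endo); C-1 from attack anti to silicon on the convex face.

Key step: step 9

**Route**

Step 1
Reactants: 1 octadec-1-yne
Product: 2 methyl nonadec-2-ynoate
Conditions: n-BuLi, THF, −78 °C; ClCO2Me, −78 to 0 °C
Reagents that add atoms: methyl chloroformate, COC(=O)Cl
Why: C-acylation of the lithium acetylide with a chloroformate is the standard entry to 2-alkynoates.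

Step 2
Reactants: 2 methyl nonadec-2-ynoate; 3 allylmagnesium bromide
Product: 5 methyl (2Z)-3-hexadecyl-2-iodohexa-2,5-dienoate, via alkenylcopper adduct 4 (not isolated)
Conditions: 3, CuBr·SMe2 (1 equiv), THF, −78 °C; add 2, −78 °C; then I2, −78 °C
Reagents that add atoms: iodine, II
Why: Syn carbocupration of the ynoate (conjugate addition of the allylcopper reagent) puts allyl on C-3 cis to copper, and iodinolysis at low temperature with retention should fix iodine cis to the allyl group, the geometry that later holds C-5 and C-8 on the same side of the C-6=C-7 alkene.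

Step 3
Reactants: 5 methyl (2Z)-3-hexadecyl-2-iodohexa-2,5-dienoate; 6 tributyl(furan-2-yl)stannane
Product: 7 methyl (2E)-2-(furan-2-yl)-3-hexadecylhexa-2,5-dienoate
Conditions: Pd2(dba)3 (cat.), AsPh3, CuI (cat.), NMP, 50 °C
Reagents that add atoms: none
Why: Stille coupling of the alkenyl iodide proceeds with retention of alkene geometry and should install the furan, a robust latent form of the cis-4-oxobutenoic acid, cis to the allyl group.

Step 4
Reactants: 7 methyl (2E)-2-(furan-2-yl)-3-hexadecylhexa-2,5-dienoate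
Product: 9 methyl (2E)-3-hexadecyl-2-(2-hydroxy-5-oxo-2,5-dihydrofuran-2-yl)hexa-2,5-dienoate, via furan endoperoxide 8 (not isolated)
Conditions: O2, visible light, tetraphenylporphyrin (cat.), i-Pr2NEt, CH2Cl2, −78 °C
Reagents that add atoms: dioxygen, O=O
Why: [4+2] addition of singlet oxygen to the furan and base-induced Kornblum–DeLaMare fragmentation of the endoperoxide at its only bridgehead C–H should give the 5-substituted 5-hydroxybutenolide (racemic hemiketal), while the electron-poor and the monosubstituted alkenes are inert to singlet oxygen at this temperature.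

Step 5
Reactants: 9 methyl (2E)-3-hexadecyl-2-(2-hydroxy-5-oxo-2,5-dihydrofuran-2-yl)hexa-2,5-dienoate; 10 (1R,2S,5R)-menthol
Product: 11 methyl (2E)-3-hexadecyl-2-[(2R)-2-{[(1R,2S,5R)-5-methyl-2-(propan-2-yl)cyclohexyl]oxy}-5-oxo-2,5-dihydrofuran-2-yl]hexa-2,5-dienoate
Conditions: 10 (3 equiv), camphor-10-sulfonic acid (cat.), benzene, reflux, 4 Å molecular sieves; chromatographic separation of the ketal epimers
Reagents that add atoms: none
Why: Acid-catalysed pseudo-ester formation (ketalisation through the planar acyloxocarbenium ion) is not face-selective, so the (2R)-ketal 11 is separated from the (2S)-ketal epimer formed beside it, which re-ionises to the same cation when returned to the same conditions, and this ketal carbon is the only stereocenter taken into the key step.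

Step 6
Reactants: 1 octadec-1-yne
Product: 12 trimethyl(octadec-1-yn-1-yl)silane
Conditions: n-BuLi, THF, −78 °C; Me3SiCl, −78 °C to rt
Reagents that add atoms: chlorotrimethylsilane, C[Si](C)(C)Cl
Why: Silylation of the lithium acetylide is routine.

Step 7
Reactants: 12 trimethyl(octadec-1-yn-1-yl)silane; 13 bromoethene
Product: 15 [(1E)-2-hexadecylbuta-1,3-dien-1-yl]trimethylsilane, via alkenyl-9-BBN 14 (not isolated)
Conditions: 9-BBN-H, THF, 0 °C to rt; then 13, Pd(PPh3)4 (cat.), 3 M NaOH aq, THF, 60 °C, sealed vessel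
Reagents that add atoms: none
Why: Syn hydroboration of the 1-silylalkyne with the hindered borane places boron on the carbon remote from silicon, and Suzuki–Miyaura coupling with retention should give the diene with silicon trans to the vinyl group.

Step 8
Reactants: 11 methyl (2E)-3-hexadecyl-2-[(2R)-2-{[(1R,2S,5R)-5-methyl-2-(propan-2-yl)cyclohexyl]oxy}-5-oxo-2,5-dihydrofuran-2-yl]hexa-2,5-dienoate; 15 [(1E)-2-hexadecylbuta-1,3-dien-1-yl]trimethylsilane
Product: 16 methyl (2E,5E,7E)-3,7-dihexadecyl-2-[(2R)-2-{[(1R,2S,5R)-5-methyl-2-(propan-2-yl)cyclohexyl]oxy}-5-oxo-2,5-dihydrofuran-2-yl]-8-(trimethylsilyl)octa-2,5,7-trienoate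
Conditions: 15 (3 equiv), second-generation Hoveyda–Grubbs catalyst RuCl2(H2IMes)(=CH-C6H4-2-Oi-Pr) (5 mol %), 1,4-benzoquinone (10 mol %), CH2Cl2, 40 °C
Reagents that add atoms: none
Why: Olefin cross-metathesis between the allyl terminus of 11 and the only unhindered alkene of 15 (the trisubstituted vinylsilane and the electron-poor alkenes are inert) should give the conjugated E alkene under thermodynamic control with loss of ethene.

Step 9
Reactants: 16 methyl (2E,5E,7E)-3,7-dihexadecyl-2-[(2R)-2-{[(1R,2S,5R)-5-methyl-2-(propan-2-yl)cyclohexyl]oxy}-5-oxo-2,5-dihydrofuran-2-yl]-8-(trimethylsilyl)octa-2,5,7-trienoate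
Product: 17 methyl (2aR,3S,5aS,8aR,8bS)-4,7-dihexadecyl-8a-{[(1R,2S,5R)-5-methyl-2-(propan-2-yl)cyclohexyl]oxy}-2-oxo-3-(trimethylsilyl)-2a,3,5a,6,8a,8b-hexahydro-2H-naphtho[1,8-bc]furan-8-carboxylate
Conditions: toluene (5 mM, degassed), BHT (cat.), 110 °C, sealed tube
Reagents that add atoms: none
Why: Thermal concerted [4+2] cycloaddition (intramolecular Diels–Alder reaction of a 1,7,9-decatriene-type substrate), closest in type to the Diels–Alder reactions of 5-alkoxybutenolides, which add dienes anti to the alkoxy group. Ring A closes as the cycloadduct ring (diene C-3, C-2, C-1, C-8a plus dienophile C-4, C-4a), and ring B closes in the same event through the new C-4a–C-8a bond as a six-membered ring in the fused type 1 mode, its four-atom tether C-5 to C-8 held in a U shape by the tetrasubstituted alkene. C-4 and C-4a come out cis because the dienophile is locked Z in the butenolide and adds suprafacially, and the absolute sense follows from the (R)-ketal carbon, since the tethered diene can only reach the butenolide face that carries the tether, which is the face anti to the menthyloxy group. C-8a and the silyl-bearing C-3 are set by the E,E diene (both substituents outside) together with the endo transition state, which puts the silyl group, the lactone carbonyl and ring B on one face (cis ring fusion). The selectivity the step needs is endo over exo, which should be secured by secondary overlap of the lactone carbonyl with the diene and by the rigid Z-alkene tether, while regiochemistry is fixed by the tether. The alkene of the product lies at C-1=C-2, one position from where the target has it, with the allylic silane placed to move it in step 10.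

Step 10
Reactants: 17 methyl (2aR,3S,5aS,8aR,8bS)-4,7-dihexadecyl-8a-{[(1R,2S,5R)-5-methyl-2-(propan-2-yl)cyclohexyl]oxy}-2-oxo-3-(trimethylsilyl)-2a,3,5a,6,8a,8b-hexahydro-2H-naphtho[1,8-bc]furan-8-carboxylate
Product: 19 methyl (2aR,5S,5aR,8aR,8bS)-5-carbamoyl-4,7-dihexadecyl-8a-{[(1R,2S,5R)-5-methyl-2-(propan-2-yl)cyclohexyl]oxy}-2-oxo-2a,5,5a,6,8a,8b-hexahydro-2H-naphtho[1,8-bc]furan-8-carboxylate, via N-chlorosulfonyl amide 18 (not isolated)
Conditions: ClSO2NCO, CH2Cl2, −78 to −20 °C; then Na2SO3, NaHCO3, H2O/THF, 0 °C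
Reagents that add atoms: chlorosulfonyl isocyanate, O=C=NS(=O)(=O)Cl
Why: Electrophilic substitution of the allylsilane (SE2′) by the isocyanate forms the C–C bond at C-1 anti to the pseudoaxial C–Si bond, which is also the open convex face of the cis-fused tricycle, so the new carbonyl carbon should end trans to the ring B carbon on C-8a while the alkene moves to C-2=C-3; the electron-poor ring B alkene does not react.

Step 11
Reactants: 19 methyl (2aR,5S,5aR,8aR,8bS)-5-carbamoyl-4,7-dihexadecyl-8a-{[(1R,2S,5R)-5-methyl-2-(propan-2-yl)cyclohexyl]oxy}-2-oxo-2a,5,5a,6,8a,8b-hexahydro-2H-naphtho[1,8-bc]furan-8-carboxylate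
Product: 21 dimethyl (2aR,5S,5aR,8aR,8bS)-4,7-dihexadecyl-8a-{[(1R,2S,5R)-5-methyl-2-(propan-2-yl)cyclohexyl]oxy}-2-oxo-2a,5,5a,6,8a,8b-hexahydro-2H-naphtho[1,8-bc]furan-5,8-dicarboxylate, via imidate salt 20 (not isolated)
Conditions: Me3OBF4, CH2Cl2, rt; then H2O/THF, rt
Reagents that add atoms: trimethyloxonium tetrafluoroborate, C[O+](C)C.F[B-](F)(F)F; water, O
Why: O-Methylation of the primary amide and hydrolysis of the imidate salt turn the amide into the methyl ester without base, so the allylic C-1 stereocenter alpha to the carbonyl should neither epimerise nor move into conjugation.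

Step 12
Reactants: 21 dimethyl (2aR,5S,5aR,8aR,8bS)-4,7-dihexadecyl-8a-{[(1R,2S,5R)-5-methyl-2-(propan-2-yl)cyclohexyl]oxy}-2-oxo-2a,5,5a,6,8a,8b-hexahydro-2H-naphtho[1,8-bc]furan-5,8-dicarboxylate
Product: 23 trimethyl (1S,4R,4aS,8aR)-2,7-dihexadecyl-5-oxo-1,4,4a,5,8,8a-hexahydronaphthalene-1,4,6-tricarboxylate, via keto acid 22 (not isolated)
Conditions: CF3CO2H/H2O/THF, rt; concentrate; then Me3SiCHN2, toluene/MeOH, 0 °C
Reagents that add atoms: water, O; trimethylsilyldiazomethane, C[Si](C)(C)C=[N+]=[N-]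
Why: Acid hydrolysis of the ketal-lactone (pseudo-ester) releases the C-5 ketone, the C-4 carboxylic acid and the auxiliary, and neutral esterification of the open keto acid with the diazoalkane should give the normal methyl ester without touching the base-sensitive cis ring fusion next to the ketone.

**Compound list**
1 | octadec-1-yne | C#CCCCCCCCCCCCCCCCC | starting material
2 | methyl nonadec-2-ynoate | COC(=O)C#CCCCCCCCCCCCCCCCC | intermediate
3 | allylmagnesium bromide | C=CC[Mg]Br | starting material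
4 | alkenylcopper adduct, methyl (2Z)-2-cuprio-3-hexadecylhexa-2,5-dienoate | [Cu]/C(C(=O)OC)=C(\CC=C)CCCCCCCCCCCCCCCC | intermediate
5 | methyl (2Z)-3-hexadecyl-2-iodohexa-2,5-dienoate | I/C(C(=O)OC)=C(\CC=C)CCCCCCCCCCCCCCCC | intermediate
6 | tributyl(furan-2-yl)stannane | CCCC[Sn](CCCC)(CCCC)c1ccco1 | starting material
7 | methyl (2E)-2-(furan-2-yl)-3-hexadecylhexa-2,5-dienoate | o1cccc1/C(C(=O)OC)=C(\CC=C)CCCCCCCCCCCCCCCC | intermediate
8 | furan endoperoxide, methyl (2E)-3-hexadecyl-2-(2,3,7-trioxabicyclo[2.2.1]hept-5-en-1-yl)hexa-2,5-dienoate | C1=CC2(OOC1O2)/C(C(=O)OC)=C(\CC=C)CCCCCCCCCCCCCCCC | intermediate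
9 | methyl (2E)-3-hexadecyl-2-(2-hydroxy-5-oxo-2,5-dihydrofuran-2-yl)hexa-2,5-dienoate (racemic hemiketal) | O=C1C=CC(O)(O1)/C(C(=O)OC)=C(\CC=C)CCCCCCCCCCCCCCCC | intermediate
10 | (1R,2S,5R)-menthol, (1R,2S,5R)-5-methyl-2-(propan-2-yl)cyclohexan-1-ol | CC(C)[C@@H]1CC[C@@H](C)C[C@H]1O | starting material
11 | methyl (2E)-3-hexadecyl-2-[(2R)-2-{[(1R,2S,5R)-5-methyl-2-(propan-2-yl)cyclohexyl]oxy}-5-oxo-2,5-dihydrofuran-2-yl]hexa-2,5-dienoate | O=C1C=C[C@](O1)(O[C@@H]2C[C@H](C)CC[C@H]2C(C)C)/C(C(=O)OC)=C(\CC=C)CCCCCCCCCCCCCCCC | intermediate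
12 | trimethyl(octadec-1-yn-1-yl)silane | C[Si](C)(C)C#CCCCCCCCCCCCCCCCC | intermediate
13 | bromoethene | C=CBr | starting material
14 | 9-[(1Z)-1-hexadecyl-2-(trimethylsilyl)ethenyl]-9-borabicyclo[3.3.1]nonane | C[Si](C)(C)/C=C(\CCCCCCCCCCCCCCCC)B1C2CCCC1CCC2 | intermediate
15 | [(1E)-2-hexadecylbuta-1,3-dien-1-yl]trimethylsilane | C=C/C(CCCCCCCCCCCCCCCC)=C/[Si](C)(C)C | intermediate
16 | methyl (2E,5E,7E)-3,7-dihexadecyl-2-[(2R)-2-{[(1R,2S,5R)-5-methyl-2-(propan-2-yl)cyclohexyl]oxy}-5-oxo-2,5-dihydrofuran-2-yl]-8-(trimethylsilyl)octa-2,5,7-trienoate | O=C1C=C[C@](O1)(O[C@@H]2C[C@H](C)CC[C@H]2C(C)C)/C(C(=O)OC)=C(\C/C=C/C(CCCCCCCCCCCCCCCC)=C/[Si](C)(C)C)CCCCCCCCCCCCCCCC | intermediate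
17 | methyl (2aR,3S,5aS,8aR,8bS)-4,7-dihexadecyl-8a-{[(1R,2S,5R)-5-methyl-2-(propan-2-yl)cyclohexyl]oxy}-2-oxo-3-(trimethylsilyl)-2a,3,5a,6,8a,8b-hexahydro-2H-naphtho[1,8-bc]furan-8-carboxylate (H-2a, H-5a and H-8b on one face; silyl group, lactone and ring B on the other) | C[Si](C)(C)[C@H]1[C@H]2C(=O)O[C@]3(O[C@@H]4C[C@H](C)CC[C@H]4C(C)C)[C@H]2[C@@H](CC(CCCCCCCCCCCCCCCC)=C3C(=O)OC)C=C1CCCCCCCCCCCCCCCC | intermediate
18 | N-chlorosulfonyl derivative of amide 19 (CONHSO2Cl on C-5 of the tricycle; stereocenters as in 19) | CCCCCCCCCCCCCCCCC1=C[C@H]2C(=O)O[C@]3(O[C@@H]4C[C@H](C)CC[C@H]4C(C)C)[C@H]2[C@@H](CC(CCCCCCCCCCCCCCCC)=C3C(=O)OC)[C@@H]1C(=O)NS(=O)(=O)Cl | intermediate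
19 | methyl (2aR,5S,5aR,8aR,8bS)-5-carbamoyl-4,7-dihexadecyl-8a-{[(1R,2S,5R)-5-methyl-2-(propan-2-yl)cyclohexyl]oxy}-2-oxo-2a,5,5a,6,8a,8b-hexahydro-2H-naphtho[1,8-bc]furan-8-carboxylate | CCCCCCCCCCCCCCCCC1=C[C@H]2C(=O)O[C@]3(O[C@@H]4C[C@H](C)CC[C@H]4C(C)C)[C@H]2[C@@H](CC(CCCCCCCCCCCCCCCC)=C3C(=O)OC)[C@@H]1C(N)=O | intermediate
20 | O-methyl imidate tetrafluoroborate of amide 19 (C(=NH2+)OMe in place of CONH2; stereocenters as in 19) | CCCCCCCCCCCCCCCCC1=C[C@H]2C(=O)O[C@]3(O[C@@H]4C[C@H](C)CC[C@H]4C(C)C)[C@H]2[C@@H](CC(CCCCCCCCCCCCCCCC)=C3C(=O)OC)[C@@H]1C(=[NH2+])OC.F[B-](F)(F)F | intermediate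
21 | dimethyl (2aR,5S,5aR,8aR,8bS)-4,7-dihexadecyl-8a-{[(1R,2S,5R)-5-methyl-2-(propan-2-yl)cyclohexyl]oxy}-2-oxo-2a,5,5a,6,8a,8b-hexahydro-2H-naphtho[1,8-bc]furan-5,8-dicarboxylate | CCCCCCCCCCCCCCCCC1=C[C@H]2C(=O)O[C@]3(O[C@@H]4C[C@H](C)CC[C@H]4C(C)C)[C@H]2[C@@H](CC(CCCCCCCCCCCCCCCC)=C3C(=O)OC)[C@@H]1C(=O)OC | intermediate
22 | (1R,4S,4aR,8aS)-3,6-dihexadecyl-4,7-bis(methoxycarbonyl)-8-oxo-1,4,4a,5,8,8a-hexahydronaphthalene-1-carboxylic acid | CCCCCCCCCCCCCCCCC1=C[C@@H](C(=O)O)[C@H]2C(=O)C(C(=O)OC)=C(CCCCCCCCCCCCCCCC)C[C@H]2[C@@H]1C(=O)OC | intermediate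
23 | trimethyl (1S,4R,4aS,8aR)-2,7-dihexadecyl-5-oxo-1,4,4a,5,8,8a-hexahydronaphthalene-1,4,6-tricarboxylate | CCCCCCCCCCCCCCCCC1=C[C@@H](C(=O)OC)[C@H]2C(=O)C(C(=O)OC)=C(CCCCCCCCCCCCCCCC)C[C@H]2[C@@H]1C(=O)OC | target

**Step count and risks**

Total steps: 12. Longest linear sequence: 10 steps (steps 1, 2, 3, 4, 5, 8, 9, 10, 11, 12, from octadec-1-yne).

Steps most likely to fail:

1. Step 9. What may go wrong is insufficient endo preference, which would give the trans ring fusion, or a cycloaddition slow enough that thermal decay of the triene competes. The fallback sets out from 9 and comes back to the route at 23. Esterification of the pseudo-acid 9 with Me3SiCHN2 should give the open-chain methyl (2Z,5E)-6-hexadecyl-5-(methoxycarbonyl)-4-oxonona-2,5,8-trienoate F1. Cross-metathesis with 15 as in step 8 should give methyl (2Z,5E,8E,10E)-6,10-dihexadecyl-5-(methoxycarbonyl)-4-oxo-11-(trimethylsilyl)undeca-2,5,8,10-tetraenoate F2. In this free Z-enedione the ketone and the ester are cis on the dienophile and can both sit endo, the arrangement that favours cis fusion in decatrienones with a ketone in the tether. Warming in toluene should therefore give racemic dimethyl (1R,2S,4aS,8aS)-3,6-dihexadecyl-8-oxo-2-(trimethylsilyl)-1,2,4a,5,8,8a-hexahydronaphthalene-1,7-dicarboxylate F3, which is separated on a chiral stationary phase from its (1S,2R,4aR,8aR) enantiomer F4. Chlorosulfonyl isocyanate then gives the N-chlorosulfonyl amide F5 and, after sulfite work-up, dimethyl (1S,4R,4aS,8aR)-1-carbamoyl-2,7-dihexadecyl-5-oxo-1,4,4a,5,8,8a-hexahydronaphthalene-4,6-dicarboxylate F6. Trimethyloxonium tetrafluoroborate (O-methyl imidate salt F7) and water then give 23.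

2. Step 10. What may go wrong is [2+2] addition of the isocyanate instead of desilylative substitution, attack of the electrophile on the acid-labile ketal, or protodesilylation without C–C bond formation. The fallback sets out from 17 and comes back at 21. Friedel–Crafts-type SE2′ acylation of the allylsilane with trichloroacetyl chloride and AlCl3 in CH2Cl2 at −78 °C should give the trichloromethyl ketone F8 (COCCl3 in place of CO2Me at C-5 of the tricycle of 21). Haloform-type methanolysis (MeOH, Et3N, DMAP cat.) then gives ester 21 with loss of chloroform.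

3. Step 8. What may go wrong is secondary metathesis at the conjugated diene, low E selectivity at the new alkene, or isomerisation of the skipped diene into conjugation. The fallback sets out from 11 and comes back at 16. Cross-metathesis of 11 with vinylboronic acid pinacol ester (same catalyst) should give the (2E,5E)-alkenylboronate, methyl 3-hexadecyl-2-[(2R)-2-(menthyloxy)-5-oxo-2,5-dihydrofuran-2-yl]-6-(4,4,5,5-tetramethyl-1,3,2-dioxaborolan-2-yl)hexa-2,5-dienoate F9. Iododeboronation with N-iodosuccinimide in MeCN should give the corresponding (2E,5E)-6-iodohexa-2,5-dienoate F10. Suzuki–Miyaura coupling of F10 with alkenylborane 14, made in the flask from 12 as in step 7 (Pd(dppf)Cl2, AsPh3, Cs2CO3, DMF/H2O, rt), then gives 16.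

Further compounds
F1 | step 9 | methyl (2Z,5E)-6-hexadecyl-5-(methoxycarbonyl)-4-oxonona-2,5,8-trienoate | COC(=O)/C=C\C(=O)/C(C(=O)OC)=C(\CC=C)CCCCCCCCCCCCCCCC
F2 | step 9 | methyl (2Z,5E,8E,10E)-6,10-dihexadecyl-5-(methoxycarbonyl)-4-oxo-11-(trimethylsilyl)undeca-2,5,8,10-tetraenoate | COC(=O)/C=C\C(=O)/C(C(=O)OC)=C(\C/C=C/C(CCCCCCCCCCCCCCCC)=C/[Si](C)(C)C)CCCCCCCCCCCCCCCC
F3 | step 9 | dimethyl (1R,2S,4aS,8aS)-3,6-dihexadecyl-8-oxo-2-(trimethylsilyl)-1,2,4a,5,8,8a-hexahydronaphthalene-1,7-dicarboxylate | C[Si](C)(C)[C@H]1[C@@H](C(=O)OC)[C@H]2C(=O)C(C(=O)OC)=C(CCCCCCCCCCCCCCCC)C[C@H]2C=C1CCCCCCCCCCCCCCCC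
F4 | step 9 | dimethyl (1S,2R,4aR,8aR)-3,6-dihexadecyl-8-oxo-2-(trimethylsilyl)-1,2,4a,5,8,8a-hexahydronaphthalene-1,7-dicarboxylate (enantiomer of F3) | C[Si](C)(C)[C@@H]1[C@H](C(=O)OC)[C@@H]2C(=O)C(C(=O)OC)=C(CCCCCCCCCCCCCCCC)C[C@@H]2C=C1CCCCCCCCCCCCCCCC
F5 | step 9 | N-chlorosulfonyl derivative of amide F6 | CCCCCCCCCCCCCCCCC1=C[C@@H](C(=O)OC)[C@H]2C(=O)C(C(=O)OC)=C(CCCCCCCCCCCCCCCC)C[C@H]2[C@@H]1C(=O)NS(=O)(=O)Cl
F6 | step 9 | dimethyl (1S,4R,4aS,8aR)-1-carbamoyl-2,7-dihexadecyl-5-oxo-1,4,4a,5,8,8a-hexahydronaphthalene-4,6-dicarboxylate | CCCCCCCCCCCCCCCCC1=C[C@@H](C(=O)OC)[C@H]2C(=O)C(C(=O)OC)=C(CCCCCCCCCCCCCCCC)C[C@H]2[C@@H]1C(N)=O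
F7 | step 9 | O-methyl imidate tetrafluoroborate of amide F6 | CCCCCCCCCCCCCCCCC1=C[C@@H](C(=O)OC)[C@H]2C(=O)C(C(=O)OC)=C(CCCCCCCCCCCCCCCC)C[C@H]2[C@@H]1C(=[NH2+])OC.F[B-](F)(F)F
F8 | step 10 | trichloromethyl ketone corresponding to ester 21 (COCCl3 in place of CO2Me at C-5 of the tricycle) | CCCCCCCCCCCCCCCCC1=C[C@H]2C(=O)O[C@]3(O[C@@H]4C[C@H](C)CC[C@H]4C(C)C)[C@H]2[C@@H](CC(CCCCCCCCCCCCCCCC)=C3C(=O)OC)[C@@H]1C(=O)C(Cl)(Cl)Cl
F9 | step 8 | methyl (2E,5E)-3-hexadecyl-2-[(2R)-2-{[(1R,2S,5R)-5-methyl-2-(propan-2-yl)cyclohexyl]oxy}-5-oxo-2,5-dihydrofuran-2-yl]-6-(4,4,5,5-tetramethyl-1,3,2-dioxaborolan-2-yl)hexa-2,5-dienoate | O=C1C=C[C@](O1)(O[C@@H]2C[C@H](C)CC[C@H]2C(C)C)/C(C(=O)OC)=C(\C/C=C/B3OC(C)(C)C(C)(C)O3)CCCCCCCCCCCCCCCC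
F10 | step 8 | methyl (2E,5E)-3-hexadecyl-6-iodo-2-[(2R)-2-{[(1R,2S,5R)-5-methyl-2-(propan-2-yl)cyclohexyl]oxy}-5-oxo-2,5-dihydrofuran-2-yl]hexa-2,5-dienoate | O=C1C=C[C@](O1)(O[C@@H]2C[C@H](C)CC[C@H]2C(C)C)/C(C(=O)OC)=C(\C/C=C/I)CCCCCCCCCCCCCCCC
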